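Read the earlier runs as one curve first, then ask what each new flask does to that curve.

| flask | G | E | remark | time |
|---|---|---|---|---|
| south-east | 0.20 M | 0.98 equiv | run made earlier |  |
| north | 0.28 M | 0.98 equiv | run made earlier |  |
| south | 0.44 M | 0.98 equiv | run made earlier |  |
| east | 0.20 M | 1.5 equiv | run made earlier |  |
| grey | 0.20 M | 0.980 equiv (fed, over 2.5 min) | all else is in the flask from the start; the feed brings no volume worth counting | 3.0 min |
| amber | 0.20 M (fed, over 2.5 min) | 0.980 equiv | all else is in the flask from the start; the feed brings no volume worth counting | 3.0 min |
| ochre | 0.20 M | 0.980 equiv | everything together at the start | 3.0 min |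
| red | 0.20 M (fed, over 40 s) | 0.980 equiv | all else is in the flask from the start; the feed brings no volume worth counting | 3.0 min |

| run | time / min | Z / % |
|---|---|---|
| south-east | 0.250 | 56 |
| south-east | 0.333 | 53 |
| south-east | 0.500 | 45 |
| south-east | 0.833 | 35 |
| south-east | 1.33 | 33 |
| south-east | 2.00 | 32 |
| south-east | 3.00 | 26 |
| north | 0.167 | 64 |
| north | 0.333 | 52 |
| north | 0.667 | 42 |
| north | 1.00 | 36 |
| north | 1.33 | 36 |
| north | 2.00 | 32 |
| north | 2.50 | 28 |
| south | 0.333 | 57 |
| south | 0.667 | 41 |
| south | 1.00 | 36 |
| south | 1.33 | 33 |
| south | 1.50 | 34 |
| south | 2.00 | 29 |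
| south | 2.50 | 30 |
| east | 0.500 | 52 |
| east | 1.00 | 40 |
| east | 1.33 | 38 |
| east | 2.00 | 35 |
| east | 2.50 | 30 |

(readings scatter by 1.5 percentage points)

- the numbers in the tables scatter with a standard deviation of 1.5 percentage points

1. the best flask by amount of Z, in percent of the G charged; "all alike" if 1.5 percentage points covers them all (grey / amber / ochre / red / all alike)
2. amount of Z at the end, in percent of the G charged, grey
3. amount of Z at the end, in percent of the G charged, amber
4. amount of Z at the end, in percent of the G charged, ochre
5. amount of Z at the end, in percent of the G charged, red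

In the south-east run, Z starts steeply: it loses 21 points between 0.250 min and 0.833 min. Then the curve bends near 0.833 min: it loses 9 points over the 2.17 min up to 3.00 min. Past such a knee, I take the logarithm of the fall in each of the 4 runs and average, which gives 0.155 min⁻¹. I call this s, the tail rate: the fraction of Z lost per minute past the knee. Drawn back to the start from the last south-east reading, the tail meets the axis at 41.3%. Drawn forward, it sinks towards zero.

My reckoning assumes that Z ages along this tail and that each flask yields as the south-east run did. Ochre repeats the south-east recipe, so it should read near 26%. A feed spreads the ages of Z at the end, so I average the tail over them. That gives 31.7% for grey and for amber, and 27.4% for red. Grey and amber therefore stand level, above red and ochre.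

The forecast, leaning to amber where I leave a tie, gives 32.5% for grey, 33.5% for amber, 26.5% for ochre and 27.5% for red, on the ground “Each link's fate therefore depends only on its age”.

The flasks give 34.6% for grey, 15.7% for amber, 26.8% for ochre and 20.7% for red, so the best is grey.

    Z ⇌ Q (K = 1.00, k = 0.0350 s⁻¹)
    2 E → J (k = 0.0790 L mol⁻¹ s⁻¹)
    G + E → Z + X (k = 2.00 L mol⁻¹ s⁻¹)
    Z → L (k = 0.00550 s⁻¹)

Amber falls below grey through two things acting together: E, the limiting reagent, goes to J, and Q falls back to Z. Without the path to J, the gap between grey and amber shrinks from 19 points to 0.13 points. Amber ends with 52% of its G unused. Amber's E stands at 0% at 2.50 min, so the tail rate should carry amber's Z from 17.1% to 15.8% at 3.00 min, and the flask holds 15.7%. Left until 8.0 min, amber should hold 7.25%, and it holds 7.10%.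

The readings were generated by integration with constants of no real substance; the scatter is artificial.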